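**Retrosynthetic overview**
- The target has two identical 2-hydroxy-5-methoxy-6-methyl-1,4-benzoquinone rings (ring A, ring B) joined C3 to C3' by an unbranched chain C1–C14, with no stereocentre. The strategy rests on this chain: C4–C11 are the eight carbons of cis-cyclooctene, and C1–C3 and C12–C14 are the butenyl arms of two identical arenes.
- The C2 hydroxyls go back to quinone epoxides, and the methoxyquinones to 3-methoxy-2-methylphenols, hence to 1,14-bis(3,5-dimethoxy-4-methylphenyl)tetradecane.
- The saturated chain goes back to the 3,11-diene, which is cut at C3=C4 and C11=C12 into two aryl butenes and cyclooctene (ring-opening cross-metathesis, ethylene lost).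
- The aryl butene comes from 3,5-dimethoxy-4-methylbenzoic acid by reduction, bromination and allyl Grignard coupling.
- Ring order: no ring is closed. Both six-membered rings are bought as arenes and oxidised to quinones at the end; the cyclooctene ring is opened in the key step.

Key step: step 4

Remark on the chemistry: the metathesis diene is expected as an E/Z mixture at both double bonds and the later bis-epoxide as a meso/racemic mixture. Both are carried on as mixtures, because the following hydrogenation and the final isomerisation remove these stereo-elements.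

**Step 1**
Reactants: 1 3,5-dimethoxy-4-methylbenzoic acid
Product: 2 (3,5-dimethoxy-4-methylphenyl)methanol
Conditions: LiAlH4, THF, 0 °C to reflux; H2O, aq NaOH work-up
Reagents that add atoms: none
Why: Hydride reduction of a carboxylic acid to the primary benzylic alcohol with LiAlH4, to which the aryl methyl ethers are inert.

**Step 2**
Reactants: 2 (3,5-dimethoxy-4-methylphenyl)methanol
Product: 3 5-(bromomethyl)-1,3-dimethoxy-2-methylbenzene
Conditions: PBr3 (0.4 equiv), CH2Cl2, 0 °C
Reagents that add atoms: phosphorus tribromide, BrP(Br)Br
Why: Activation of the benzylic alcohol as its phosphite ester and SN2 displacement by bromide, a standard benzylic bromination under which the ring ethers survive.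

**Step 3**
Reactants: 3 5-(bromomethyl)-1,3-dimethoxy-2-methylbenzene; 4 allylmagnesium bromide
Product: 5 5-(but-3-en-1-yl)-1,3-dimethoxy-2-methylbenzene
Conditions: 4 (1.3 equiv, Et2O solution), THF, 0 °C to rt, 3 added slowly; aq NH4Cl
Reagents that add atoms: none
Why: Uncatalysed coupling of an allylic Grignard reagent with a benzylic bromide (SN2-type C(sp3)–C(sp3) bond formation), with slow addition of 3 to excess 4 to keep Wurtz-type bibenzyl formation low.

**Step 4**
Reactants: 5 5-(but-3-en-1-yl)-1,3-dimethoxy-2-methylbenzene (6 equiv); 6 cis-cyclooctene (1 equiv)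
Product: 8 (3E,11E)-1,14-bis(3,5-dimethoxy-4-methylphenyl)tetradeca-3,11-diene as the major isomer of an E/Z mixture, via hexene homodimer 7 (not isolated)
Conditions: second-generation Grubbs catalyst (H2IMes)(PCy3)Cl2Ru=CHPh (2 mol %), CH2Cl2, 40 °C, Ar sweep; 6 added over 8 h by syringe pump; ethyl vinyl ether quench
Reagents that add atoms: none
Why: The catalyst benzylidene exchanges with 5 to give a ruthenium alkylidene that adds across the strained cis double bond of 6 by [2+2] cycloaddition and cycloreversion, and the ring-opened alkylidene is capped by a second molecule of 5 or by homodimer 7 (formed from 5 with loss of ethylene and re-entering by secondary metathesis), so that C3=C4 and C11=C12 are formed and C4–C11 come from the eight ring carbons. The closest known reaction type is ring-opening cross-metathesis of cyclooctene with terminal alkenes to end-capped dienes, with the alkene acting as chain-transfer agent. No ring is closed; the eight-membered carbocycle is opened, and release of its ring strain together with loss of ethylene drives the reaction. No stereocentre is created, and the geometry of the two new double bonds is immaterial because step 5 saturates them. The selectivity needed is insertion of exactly one cyclooctene unit between two aryl butene caps; nothing in the substrate enforces this, so it is secured statistically by the excess of 5 and the slow addition of 6, which keep the capping alkene in large excess over ring-opened chain ends. Unreacted 5 and 7 should be recoverable by chromatography and reusable in the same reaction.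

**Step 5**
Reactants: 8 (3E,11E)-1,14-bis(3,5-dimethoxy-4-methylphenyl)tetradeca-3,11-diene (E/Z mixture)
Product: 9 1,14-bis(3,5-dimethoxy-4-methylphenyl)tetradecane
Conditions: H2 (1 atm), 10% Pd/C, EtOAc, rt
Reagents that add atoms: none
Why: Heterogeneous catalytic hydrogenation of two disubstituted alkenes over Pd/C, in which all alkene isomers converge on one alkane and the arenes and aryl ethers are untouched.

**Step 6**
Reactants: 9 1,14-bis(3,5-dimethoxy-4-methylphenyl)tetradecane
Product: 10 5,5'-(tetradecane-1,14-diyl)bis(3-methoxy-2-methylphenol)
Conditions: NaSEt (6 equiv), DMF, 140 °C; aq HCl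
Reagents that add atoms: none
Why: SN2 O-demethylation by ethanethiolate, which should stop at one ether per ring because the phenoxide formed would have to leave as a dianion in a second cleavage; the two methoxy groups of each ring are equivalent, so there is no regiochemical question.

**Step 7**
Reactants: 10 5,5'-(tetradecane-1,14-diyl)bis(3-methoxy-2-methylphenol)
Product: 11 5,5'-(tetradecane-1,14-diyl)bis(3-methoxy-2-methyl-1,4-benzoquinone)
Conditions: (KSO3)2NO (5 equiv), KH2PO4, Aliquat 336 (cat.), CH2Cl2/H2O, rt
Reagents that add atoms: potassium nitrosodisulfonate (KSO3)2NO, [O]N(S(=O)(=O)[O-])S(=O)(=O)[O-].[K+].[K+]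
Why: Teuber oxidation, in which one nitrosodisulfonate radical abstracts the phenolic hydrogen and a second traps the phenoxyl radical at the free para carbon (between the methoxy group and the chain), and loss of imidodisulfonate gives the para-quinone.

**Step 8**
Reactants: 11 5,5'-(tetradecane-1,14-diyl)bis(3-methoxy-2-methyl-1,4-benzoquinone)
Product: 12 1,14-bis(3-methoxy-4-methyl-2,5-dioxo-7-oxabicyclo[4.1.0]hept-3-en-1-yl)tetradecane (meso/racemic mixture)
Conditions: 30% aq H2O2, Na2CO3, THF/EtOH/H2O, 0 °C to rt
Reagents that add atoms: hydrogen peroxide, OO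
Why: Weitz–Scheffer nucleophilic epoxidation, in which hydroperoxide adds at the unsubstituted CH of the alkyl-bearing enedione double bond and closes to the necessarily cis-fused oxirane, while the methoxy/methyl double bond is a tetrasubstituted vinylogous ester and far less electrophilic; the face at each ring is uncontrolled and irrelevant, since these stereocentres vanish in step 9.

**Step 9**
Reactants: 12 1,14-bis(3-methoxy-4-methyl-2,5-dioxo-7-oxabicyclo[4.1.0]hept-3-en-1-yl)tetradecane
Product: 13 3,3'-(tetradecane-1,14-diyl)bis(2-hydroxy-5-methoxy-6-methyl-1,4-benzoquinone) (CNP0278640.0)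
Conditions: conc. H2SO4, AcOH, 0 °C to rt; then ice-water
Reagents that add atoms: none
Why: Acid-catalysed isomerisation of a quinone epoxide to the hydroxyquinone (the classical conversion of 2-methyl-1,4-naphthoquinone oxide into phthiocol), in which the protonated oxirane opens at the alkyl-bearing carbon and loss of the α-hydrogen leaves the hydroxyl on the former CH carbon without change of molecular formula.

**Compound list**
1 | 3,5-dimethoxy-4-methylbenzoic acid | COc1cc(C(=O)O)cc(OC)c1C | starting material
2 | (3,5-dimethoxy-4-methylphenyl)methanol | COc1cc(CO)cc(OC)c1C | intermediate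
3 | 5-(bromomethyl)-1,3-dimethoxy-2-methylbenzene | COc1cc(CBr)cc(OC)c1C | intermediate
4 | allylmagnesium bromide | C=CC[Mg]Br | starting material
5 | 5-(but-3-en-1-yl)-1,3-dimethoxy-2-methylbenzene | COc1cc(CCC=C)cc(OC)c1C | intermediate
6 | cis-cyclooctene | C1CCCC/C=C\C1 | starting material
7 | (E)-1,6-bis(3,5-dimethoxy-4-methylphenyl)hex-3-ene (homodimer of 5, E/Z mixture, E drawn) | COc1cc(CC/C=C/CCc2cc(OC)c(C)c(OC)c2)cc(OC)c1C | intermediate (not isolated)
8 | (3E,11E)-1,14-bis(3,5-dimethoxy-4-methylphenyl)tetradeca-3,11-diene (major geometry of an E/Z mixture) | COc1cc(CC/C=C/CCCCCC/C=C/CCc2cc(OC)c(C)c(OC)c2)cc(OC)c1C | intermediate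
9 | 1,14-bis(3,5-dimethoxy-4-methylphenyl)tetradecane | COc1cc(CCCCCCCCCCCCCCc2cc(OC)c(C)c(OC)c2)cc(OC)c1C | intermediate
10 | 5,5'-(tetradecane-1,14-diyl)bis(3-methoxy-2-methylphenol) | COc1cc(CCCCCCCCCCCCCCc2cc(O)c(C)c(OC)c2)cc(O)c1C | intermediate
11 | 5,5'-(tetradecane-1,14-diyl)bis(3-methoxy-2-methyl-1,4-benzoquinone) | COC1=C(C)C(=O)C=C(CCCCCCCCCCCCCCC2=CC(=O)C(C)=C(OC)C2=O)C1=O | intermediate
12 | 1,14-bis(3-methoxy-4-methyl-2,5-dioxo-7-oxabicyclo[4.1.0]hept-3-en-1-yl)tetradecane (each oxirane cis-fused; meso/racemic mixture, so no descriptors given) | COC1=C(C)C(=O)C2OC2(CCCCCCCCCCCCCCC23OC2C(=O)C(C)=C(OC)C3=O)C1=O | intermediate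
13 | 3,3'-(tetradecane-1,14-diyl)bis(2-hydroxy-5-methoxy-6-methyl-1,4-benzoquinone) (no stereocentre) | COC1=C(C)C(=O)C(O)=C(CCCCCCCCCCCCCCC2=C(O)C(=O)C(C)=C(OC)C2=O)C1=O | target

**Step count**
Total steps: 9. Longest linear sequence: 9 steps (1 to 13).

**Steps most likely to fail**

Step 4. More than one cyclooctene unit may be inserted before capping, giving a distribution of end-capped oligomers that differ by C8H14. Ruthenium hydride species may also migrate the double bonds and scramble the chain length by single CH2 units. Fallback, setting out from 3 and returning at 9: commercial 1,12-dibromododecane and Mg in THF give dodecane-1,12-diylbis(magnesium bromide) F1. F1 is coupled with two equivalents of benzyl bromide 3 under Li2CuCl4 catalysis (THF, −20 to 0 °C). This copper-catalysed Grignard–benzyl halide coupling fixes the chain at 1 + 12 + 1 carbons and should give 9 directly, bypassing steps 3 to 5.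

Step 8. Hydroxide or hydroperoxide may attack the methoxy-bearing carbon with loss of the methoxy group, the quinone ring may be cleaved by alkaline peroxide, and low solubility of the lipophilic bisquinone may stall the reaction after one ring. Fallback, setting out from 11 and returning at 13: Thiele–Winter acetoxylation (Ac2O, BF3·OEt2, rt) places an acetoxy group on the only free ring carbon of each quinone and should give 1,14-bis(2,3,6-triacetoxy-5-methoxy-4-methylphenyl)tetradecane F2. Acid methanolysis (HCl, MeOH, reflux) gives 1,14-bis(2,3,6-trihydroxy-5-methoxy-4-methylphenyl)tetradecane F3, and oxidation of F3 with aqueous FeCl3 should give 13. Steps 8 and 9 are bypassed.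

Step 6. Ether cleavage across four methoxy groups may stop short or run on, giving mixtures of phenols that are hard to separate. Fallback, setting out from 9 and returning at 11: NBS (2 equiv, MeCN, 0 °C) brominates each ring at the position para to one methoxy group and ortho to the chain, to give 1,14-bis(2-bromo-3,5-dimethoxy-4-methylphenyl)tetradecane F4. Bromine–lithium exchange (n-BuLi, THF, −78 °C), borylation with B(OMe)3 and oxidation (H2O2, NaOH) give 1,14-bis(2-hydroxy-3,5-dimethoxy-4-methylphenyl)tetradecane F5. Oxidative demethylation of this para-methoxyphenol with (NH4)2Ce(NO3)6 in MeCN/H2O at 0 °C should give bisquinone 11. Steps 6 and 7 are bypassed.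

**Further compounds**
F1 | step 4 | dodecane-1,12-diylbis(magnesium bromide) | Br[Mg]CCCCCCCCCCCC[Mg]Br
F2 | step 8 | 1,14-bis(2,3,6-triacetoxy-5-methoxy-4-methylphenyl)tetradecane | COc1c(C)c(OC(C)=O)c(OC(C)=O)c(CCCCCCCCCCCCCCc2c(OC(C)=O)c(OC(C)=O)c(C)c(OC)c2OC(C)=O)c1OC(C)=O
F3 | step 8 | 1,14-bis(2,3,6-trihydroxy-5-methoxy-4-methylphenyl)tetradecane | COc1c(C)c(O)c(O)c(CCCCCCCCCCCCCCc2c(O)c(O)c(C)c(OC)c2O)c1O
F4 | step 6 | 1,14-bis(2-bromo-3,5-dimethoxy-4-methylphenyl)tetradecane | COc1cc(CCCCCCCCCCCCCCc2cc(OC)c(C)c(OC)c2Br)c(Br)c(OC)c1C
F5 | step 6 | 1,14-bis(2-hydroxy-3,5-dimethoxy-4-methylphenyl)tetradecane | COc1cc(CCCCCCCCCCCCCCc2cc(OC)c(C)c(OC)c2O)c(O)c(OC)c1C
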